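The target is cut at C8–C9, the bond between the 8(17)-exocyclic methylene carbon of ring B and the C9 methine that carries the side chain. A palladium hydride reductive cyclisation of a 1,7-enyne makes this bond, closes ring B, leaves C8 as the exocyclic methylene and sets C9 in one operation. Its substrate is a fully substituted ring A: a terminal butynyl arm on C5 and an (E)-3-(3-furyl)propenyl arm on C10, trans to each other, with the 3,18-diol held as a trans-fused acetonide that locks the chair. Ring A comes from desymmetrised 2-methylcyclohexane-1,3-dione; the furan is unmasked late as the Z-enediol after angeloylation.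

Key step: step 15

Assumption: atoms carry labdane numbers throughout (C18 is the oxygenated C4 substituent, C19 the C4 methyl, C20 the C10 methyl), and the reductase of step 3 is the member of a commercial ketoreductase panel that gives the trans ketol.

Step 1
Reactants: 1 2-methylcyclohexane-1,3-dione; 2 formaldehyde
Product: 3 2-(hydroxymethyl)-2-methylcyclohexane-1,3-dione
Conditions: 37% aq. HCHO, NaHCO3 (cat.), THF/H2O, rt
Reagents that add atoms: none
Why: Tollens-type aldol addition of the dione enolate through C2 to formaldehyde should stop at the quaternary mono-adduct because no acidic C–H remains.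

Step 2
Reactants: 3 hydroxymethyl dione
Product: 4 2-{[tert-butyl(dimethyl)silyl]oxymethyl}-2-methylcyclohexane-1,3-dione
Conditions: TBSCl, imidazole, CH2Cl2, 0 °C
Reagents that add atoms: tert-butyldimethylsilyl chloride, CC(C)(C)[Si](C)(C)Cl
Why: Imidazole-mediated O-silylation of the primary alcohol should block retro-aldol loss of formaldehyde in the aqueous step that follows.

Step 3
Reactants: 4 silyl ether dione
Product: 5 (2S,3R)-2-{[tert-butyl(dimethyl)silyl]oxymethyl}-3-hydroxy-2-methylcyclohexan-1-one (hydroxyl trans to the silyloxymethyl group, cis to the methyl)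
Conditions: ketoreductase, NADP+ (cat.), i-PrOH, KH2PO4/K2HPO4 buffer pH 7, DMSO (5%), 30 °C
Reagents that add atoms: none
Why: Enzymatic desymmetrising carbonyl reduction, known for 2,2-disubstituted cyclohexane-1,3-diones, should reduce one enantiotopic carbonyl from one face, so that the active site sets C3 (R, oxygen trans to C18) and with it the quaternary C4 (S).

Step 4
Reactants: 5 trans ketol
Product: 7 (4aS,8aR)-2,2,4a-trimethylhexahydro-4H-1,3-benzodioxin-5-one (trans-fused 3,18-acetonide, ketone at C5), via diol ketone 6 (not isolated)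
Conditions: CSA (cat.), MeOH, rt; then 2,2-dimethoxypropane, acetone, CSA (cat.), rt
Reagents that add atoms: 2,2-dimethoxypropane, COC(C)(C)OC
Why: Acid methanolysis of the silyl ether and ketal exchange should give the trans-fused 1,3-dioxane, which locks ring A in the chair with the C19 methyl axial for the later face-selective steps.

Step 5
Reactants: 7 acetonide ketone
Product: 8 (4aS,8aR)-2,2,4a,6-tetramethylhexahydro-4H-1,3-benzodioxin-5-one (both C10 epimers)
Conditions: LiN(i-Pr)2, THF, −78 °C; MeI, −78 → 0 °C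
Reagents that add atoms: iodomethane, CI
Why: Kinetic enolate alkylation can occur only at C10 because C4 is quaternary, and the configuration of the new C10 centre does not matter since step 6 makes it planar.

Step 6
Reactants: 8 methyl ketone
Product: 9 (4aS,8aR)-2,2,4a,6-tetramethyl-4a,7,8,8a-tetrahydro-4H-1,3-benzodioxin-5-yl trifluoromethanesulfonate (C5=C10 enol triflate)
Conditions: KN(SiMe3)2, THF, −78 °C; PhNTf2, −78 → 0 °C
Reagents that add atoms: N-phenylbis(trifluoromethanesulfonimide), O=S(=O)(N(c1ccccc1)S(=O)(=O)C(F)(F)F)C(F)(F)F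
Why: Enolate O-sulfonylation, in which the single enolisable hydrogen at C10 forces the tetrasubstituted C5=C10 enol triflate.

Step 7
Reactants: 9 enol triflate
Product: 10 methyl (4aS,8aR)-2,2,4a,6-tetramethyl-4a,7,8,8a-tetrahydro-4H-1,3-benzodioxine-5-carboxylate
Conditions: Pd(OAc)2 (5 mol %), 1,3-bis(diphenylphosphino)propane, CO (1 atm), Et3N, MeOH/DMF, 60 °C
Reagents that add atoms: carbon monoxide, [C-]#[O+]; methanol, CO
Why: Palladium-catalysed alkoxycarbonylation of an enol triflate (oxidative addition to zerovalent palladium, CO insertion, methanolysis) should install C6 on C5.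

Step 8
Reactants: 10 unsaturated ester
Product: 11 [(4aS,8aR)-2,2,4a,6-tetramethyl-4a,7,8,8a-tetrahydro-4H-1,3-benzodioxin-5-yl]methanol
Conditions: i-Bu2AlH (2.5 equiv), CH2Cl2, −78 → 0 °C
Reagents that add atoms: none
Why: Aluminium hydride 1,2-reduction of the conjugated ester should give the allylic alcohol without touching the acetonide.

Step 9
Reactants: 11 allylic alcohol
Product: 12 diethyl [(4aS,8aR)-2,2,4a,6-tetramethyl-4a,7,8,8a-tetrahydro-4H-1,3-benzodioxin-5-yl]methyl phosphate
Conditions: ClP(O)(OEt)2, Et3N, DMAP (cat.), CH2Cl2, 0 °C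
Reagents that add atoms: diethyl chlorophosphate, CCOP(=O)(Cl)OCC
Why: O-Phosphorylation turns the primary allylic alcohol into the leaving group best suited to copper-catalysed γ-selective allylic substitution.

Step 10
Reactants: 13 furan-3-ylmethanol
Product: 14 3-(bromomethyl)furan
Conditions: PBr3, pyridine (cat.), Et2O, −10 → 0 °C; used at once
Reagents that add atoms: phosphorus tribromide, BrP(Br)Br
Why: Alcohol-to-bromide substitution through the phosphite ester (SN2 by bromide) should give the labile furfuryl-type bromide, which is used without storage.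

Step 11
Reactants: 14 3-(bromomethyl)furan; 15 ethynylmagnesium bromide
Product: 16 3-(prop-2-yn-1-yl)furan
Conditions: HC≡CMgBr (3 equiv), CuBr·SMe2 (5 mol %), THF, 0 °C → rt
Reagents that add atoms: none
Why: Copper-catalysed cross-coupling of a benzylic-type bromide with an alkynyl Grignard reagent, with the excess of Grignard reagent suppressing double alkylation.

Step 12
Reactants: 12 allylic phosphate; 16 3-(prop-2-yn-1-yl)furan
Product: 18 (4aS,6S,8aR)-6-[(1E)-3-(furan-3-yl)prop-1-en-1-yl]-2,2,4a,6-tetramethyl-5-methylidenehexahydro-4H-1,3-benzodioxine (alkenyl arm on C10 trans to C19, exocyclic C5=C6), via alkenylalane 17 (not isolated)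
Conditions: 16, i-Bu2AlH, hexanes, 55 °C; then 12, CuCl(IMes) (5 mol %; IMes = 1,3-dimesitylimidazol-2-ylidene), THF, −15 °C → rt
Reagents that add atoms: none
Why: syn-Hydroalumination gives the (E)-alkenylalane, and copper-catalysed SN2′ allylic substitution, a known way to all-carbon quaternary centres from γ,γ-disubstituted allylic phosphates, should deliver the alkenyl group to C10 with shift of the alkene to C5=C6, on the face anti to the axial C19 methyl of the acetonide-locked half-chair, which sets C10 (S).

Step 13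
Reactants: 18 ring A diene
Product: 20 [(4aS,5S,6S,8aR)-6-[(1E)-3-(furan-3-yl)prop-1-en-1-yl]-2,2,4a,6-tetramethylhexahydro-4H-1,3-benzodioxin-5-yl]methanol (C6 alcohol, arms trans), via alkylborane 19 (not isolated)
Conditions: 9-BBN, THF, 60 °C; then NaOH, H2O2, H2O, 0 °C → rt
Reagents that add atoms: hydrogen peroxide, OO
Why: Hydroboration–oxidation, in which 9-BBN should pick the 1,1-disubstituted alkene over the hindered E-alkene and the furan, place boron on C6 and deliver hydrogen to C5 from the face opposite the two axial methyls C19 and C20, which sets C5 (S) with the two arms trans.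

Step 14
Reactants: 20 C6 alcohol; 21 propargyl bromide
Product: 23 (4aS,5S,6S,8aR)-5-(but-3-yn-1-yl)-6-[(1E)-3-(furan-3-yl)prop-1-en-1-yl]-2,2,4a,6-tetramethylhexahydro-4H-1,3-benzodioxine (ring A 1,7-enyne), via triflate 22 (not isolated)
Conditions: Tf2O, 2,6-lutidine, CH2Cl2, −78 °C; then LiCH2C≡CLi (from 21, n-BuLi 2 equiv, TMEDA, Et2O, −78 °C), THF, −78 → −20 °C; aq. NH4Cl
Reagents that add atoms: none
Why: SN2 alkylation of 1,3-dilithiopropyne, which reacts at its propargylic carbon, by the primary triflate should give the terminal but-3-ynyl arm directly after protonation.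

Step 15
Reactants: 23 ring A 1,7-enyne
Product: 24 (3R,4S,5S,9R,10S)-15,16-epoxy-ent-labda-8(17),13(16),14-triene-3,18-diol acetonide
Conditions: Pd2(dba)3·CHCl3 (2.5 mol %), P(o-tol)3 (10 mol %), AcOH (2 equiv), Et3SiH (10 equiv), toluene, rt → 50 °C
Reagents that add atoms: none
Why: Zerovalent palladium and acetic acid form a palladium hydride that adds syn across the terminal alkyne with palladium on C8, the vinylpalladium inserts the C9=C11 alkene to form C8–C9, and the C11 alkylpalladium is reduced by Et3SiH before β-hydride elimination. The closest known reaction type is the palladium-catalysed reductive cyclisation of 1,6- and 1,7-enynes with a silane as the terminal hydride donor. Ring B closes in the 6-exo-trig mode through a chair-like transition state fused trans to the acetonide-locked ring A chair, because both tether ends (C6 on C5, C9 on C10) are equatorial. The new C9 centre is controlled by this chair: C11 sits equatorial and cis to the axial C20 methyl, since the alternative puts C11 and the palladium axial, syn to H5 and H7. The step needs hydride capture to outrun β-hydride elimination towards C12 or C9, which the large excess of silane is meant to secure, and it needs regioselective hydropalladation, which the terminal alkyne and the tethered alkene secure; furan and acetonide are spectators.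

Step 16
Reactants: 24 cyclised acetonide
Product: 25 (3R,4S,5S,9R,10S)-15,16-epoxy-ent-labda-8(17),13(16),14-triene-3,18-diol
Conditions: PPTS (cat.), MeOH, 40 °C
Reagents that add atoms: none
Why: Acid-catalysed ketal exchange with methanol should remove the acetonide under conditions too mild to isomerise the exocyclic alkene or open the furan.

Step 17
Reactants: 25 3,18-diol
Product: 26 18-O-tert-butyldimethylsilyl ether of 25 (C3 hydroxyl free)
Conditions: TBSCl (1.1 equiv), imidazole, CH2Cl2, 0 °C
Reagents that add atoms: tert-butyldimethylsilyl chloride, CC(C)(C)[Si](C)(C)Cl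
Why: Selective silylation, in which the primary C18 hydroxyl should react far faster than the secondary C3 hydroxyl next to quaternary C4.

Step 18
Reactants: 26 18-O-silyl alcohol; 27 angelic acid ((Z)-2-methylbut-2-enoic acid)
Product: 29 (3R,4S,5S,9R,10S)-18-(tert-butyldimethylsilyloxy)-15,16-epoxy-ent-labda-8(17),13(16),14-trien-3-yl (Z)-2-methylbut-2-enoate, via mixed anhydride 28 (not isolated)
Conditions: 27, 2,4,6-trichlorobenzoyl chloride, Et3N, toluene, rt; then 26, NaHCO3, toluene, 90 °C
Reagents that add atoms: none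
Why: Yamaguchi-type mixed anhydride esterification run without 4-dimethylaminopyridine, in which the C3 hydroxyl attacks the unhindered angeloyl carbonyl and the absence of a nucleophilic amine avoids the addition–elimination path that isomerises angelate to tiglate.

Step 19
Reactants: 29 furan angelate
Product: 32 (3R,4S,5S,9R,10S,13Z)-18-(tert-butyldimethylsilyloxy)-15,16-dihydroxy-ent-labda-8(17),13-dien-3-yl (Z)-2-methylbut-2-enoate, via endoperoxide 30 (not isolated), via enedial 31 (not isolated)
Conditions: O2, tetraphenylporphyrin (cat.), hν, CH2Cl2, −78 °C; Me2S, −78 → −40 °C; then NaBH4, CeCl3·7H2O, MeOH, −78 → 0 °C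
Reagents that add atoms: oxygen, O=O
Why: [4+2] photooxygenation of the furan by singlet oxygen, sulfide reduction of the endoperoxide to the cis-enedial and Luche 1,2-reduction should give the diol with the Z geometry inherited from the ring, while the electron-poor angelate and the 1,1-disubstituted alkene react far more slowly with singlet oxygen and the ester is inert to NaBH4.

Step 20
Reactants: 32 silylated enediol
Product: 33 CNP0237954.1, (3R,4S,5S,9R,10S,13Z)-15,16,18-trihydroxy-ent-labda-8(17),13-dien-3-yl (Z)-2-methylbut-2-enoate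
Conditions: HF·pyridine, pyridine, THF, 0 °C → rt
Reagents that add atoms: none
Why: Fluoride-mediated desilylation under buffered, weakly acidic conditions should free the C18 hydroxyl without base-induced acyl migration from O3 to O18.

Compound list
1 | 2-methylcyclohexane-1,3-dione | CC1C(=O)CCCC1=O | starting material
2 | formaldehyde (37% aqueous) | C=O | starting material
3 | 2-(hydroxymethyl)-2-methylcyclohexane-1,3-dione | CC1(CO)C(=O)CCCC1=O | intermediate
4 | 2-{[tert-butyl(dimethyl)silyl]oxymethyl}-2-methylcyclohexane-1,3-dione | CC1(CO[Si](C)(C)C(C)(C)C)C(=O)CCCC1=O | intermediate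
5 | (2S,3R)-2-{[tert-butyl(dimethyl)silyl]oxymethyl}-3-hydroxy-2-methylcyclohexan-1-one | O=C1CCC[C@@H](O)[C@]1(C)CO[Si](C)(C)C(C)(C)C | intermediate
6 | (2S,3R)-3-hydroxy-2-(hydroxymethyl)-2-methylcyclohexan-1-one (not isolated) | O=C1CCC[C@@H](O)[C@]1(C)CO | intermediate
7 | (4aS,8aR)-2,2,4a-trimethylhexahydro-4H-1,3-benzodioxin-5-one | O=C1CCC[C@H]2OC(C)(C)OC[C@]12C | intermediate
8 | (4aS,8aR)-2,2,4a,6-tetramethylhexahydro-4H-1,3-benzodioxin-5-one (C10 epimers) | O=C1C(C)CC[C@H]2OC(C)(C)OC[C@]12C | intermediate
9 | (4aS,8aR)-2,2,4a,6-tetramethyl-4a,7,8,8a-tetrahydro-4H-1,3-benzodioxin-5-yl trifluoromethanesulfonate | O=S(=O)(OC1=C(C)CC[C@H]2OC(C)(C)OC[C@]12C)C(F)(F)F | intermediate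
10 | methyl (4aS,8aR)-2,2,4a,6-tetramethyl-4a,7,8,8a-tetrahydro-4H-1,3-benzodioxine-5-carboxylate | COC(=O)C1=C(C)CC[C@H]2OC(C)(C)OC[C@]12C | intermediate
11 | [(4aS,8aR)-2,2,4a,6-tetramethyl-4a,7,8,8a-tetrahydro-4H-1,3-benzodioxin-5-yl]methanol | OCC1=C(C)CC[C@H]2OC(C)(C)OC[C@]12C | intermediate
12 | diethyl [(4aS,8aR)-2,2,4a,6-tetramethyl-4a,7,8,8a-tetrahydro-4H-1,3-benzodioxin-5-yl]methyl phosphate | CCOP(=O)(OCC)OCC1=C(C)CC[C@H]2OC(C)(C)OC[C@]12C | intermediate
13 | furan-3-ylmethanol | OCc1ccoc1 | starting material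
14 | 3-(bromomethyl)furan | BrCc1ccoc1 | intermediate
15 | ethynylmagnesium bromide | C#C[Mg]Br | starting material
16 | 3-(prop-2-yn-1-yl)furan | C#CCc1ccoc1 | intermediate
17 | (E)-[3-(furan-3-yl)prop-1-en-1-yl]bis(2-methylpropyl)aluminium (not isolated) | CC(C)C[Al](CC(C)C)/C=C/Cc1ccoc1 | intermediate
18 | (4aS,6S,8aR)-6-[(1E)-3-(furan-3-yl)prop-1-en-1-yl]-2,2,4a,6-tetramethyl-5-methylidenehexahydro-4H-1,3-benzodioxine | C=C1[C@@](C)(CC[C@H]2OC(C)(C)OC[C@]12C)/C=C/Cc1ccoc1 | intermediate
19 | B-alkyl-9-borabicyclo[3.3.1]nonane adduct of 18 at C6 (not isolated) | B1(C[C@H]2[C@@](C)(CC[C@H]3OC(C)(C)OC[C@]23C)/C=C/Cc2ccoc2)C2CCCC1CCC2 | intermediate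
20 | [(4aS,5S,6S,8aR)-6-[(1E)-3-(furan-3-yl)prop-1-en-1-yl]-2,2,4a,6-tetramethylhexahydro-4H-1,3-benzodioxin-5-yl]methanol | OC[C@H]1[C@@](C)(CC[C@H]2OC(C)(C)OC[C@]12C)/C=C/Cc1ccoc1 | intermediate
21 | propargyl bromide (3-bromoprop-1-yne) | C#CCBr | starting material
22 | trifluoromethanesulfonate of 20 (not isolated) | O=S(=O)(OC[C@H]1[C@@](C)(CC[C@H]2OC(C)(C)OC[C@]12C)/C=C/Cc1ccoc1)C(F)(F)F | intermediate
23 | (4aS,5S,6S,8aR)-5-(but-3-yn-1-yl)-6-[(1E)-3-(furan-3-yl)prop-1-en-1-yl]-2,2,4a,6-tetramethylhexahydro-4H-1,3-benzodioxine | C#CCC[C@H]1[C@@](C)(CC[C@H]2OC(C)(C)OC[C@]12C)/C=C/Cc1ccoc1 | intermediate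
24 | (3R,4S,5S,9R,10S)-15,16-epoxy-ent-labda-8(17),13(16),14-triene-3,18-diol acetonide | C=C1CC[C@H]2[C@@](C)(CC[C@H]3OC(C)(C)OC[C@]23C)[C@@H]1CCc1ccoc1 | intermediate
25 | (3R,4S,5S,9R,10S)-15,16-epoxy-ent-labda-8(17),13(16),14-triene-3,18-diol | C=C1CC[C@H]2[C@@](C)(CC[C@@H](O)[C@]2(C)CO)[C@@H]1CCc1ccoc1 | intermediate
26 | 18-O-tert-butyldimethylsilyl ether of 25 | C=C1CC[C@H]2[C@@](C)(CC[C@@H](O)[C@]2(C)CO[Si](C)(C)C(C)(C)C)[C@@H]1CCc1ccoc1 | intermediate
27 | angelic acid, (Z)-2-methylbut-2-enoic acid | C/C=C(/C)C(=O)O | starting material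
28 | (Z)-2-methylbut-2-enoic 2,4,6-trichlorobenzoic anhydride (not isolated) | C/C=C(/C)C(=O)OC(=O)c1c(Cl)cc(Cl)cc1Cl | intermediate
29 | 3-O-angeloyl 18-O-tert-butyldimethylsilyl derivative of 25 | C=C1CC[C@H]2[C@@](C)(CC[C@@H](OC(=O)/C(C)=C\C)[C@]2(C)CO[Si](C)(C)C(C)(C)C)[C@@H]1CCc1ccoc1 | intermediate
30 | furan 2,5-endoperoxide of 29 (not isolated) | C=C1CC[C@H]2[C@@](C)(CC[C@@H](OC(=O)/C(C)=C\C)[C@]2(C)CO[Si](C)(C)C(C)(C)C)[C@@H]1CCC1=CC2OOC1O2 | intermediate
31 | (13Z)-15,16-dial from 29 (not isolated) | C=C1CC[C@H]2[C@@](C)(CC[C@@H](OC(=O)/C(C)=C\C)[C@]2(C)CO[Si](C)(C)C(C)(C)C)[C@@H]1CC/C(=C/C=O)C=O | intermediate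
32 | (13Z)-15,16-diol, 3-O-angeloyl, 18-O-tert-butyldimethylsilyl | C=C1CC[C@H]2[C@@](C)(CC[C@@H](OC(=O)/C(C)=C\C)[C@]2(C)CO[Si](C)(C)C(C)(C)C)[C@@H]1CC/C(=C/CO)CO | intermediate
33 | CNP0237954.1, (3R,4S,5S,9R,10S,13Z)-15,16,18-trihydroxy-ent-labda-8(17),13-dien-3-yl (Z)-2-methylbut-2-enoate | C=C1CC[C@H]2[C@@](C)(CC[C@@H](OC(=O)/C(C)=C\C)[C@]2(C)CO)[C@@H]1CC/C(=C/CO)CO | target

Total step count: 20 (18 in the main line, 2 for the furan alkyne 16).
Longest linear sequence: 18 steps, from 1 to 33 (steps 1–9 and 12–20).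

Steps most likely to fail

Step 15. β-Hydride elimination of the C11 alkylpalladium (towards C12, into conjugation with the furan, or towards C9) may outrun silane capture, or insertion into the hindered C9=C11 alkene may be slow or poorly face-selective. The fallback sets out from 23 and replaces palladium by a tin-hydride radical cyclisation. Bu3SnH and AIBN in benzene at 80 °C should add a stannyl radical to C17; the C8 vinyl radical should close ring B 6-exo onto C9 through the same chair, and the C11 radical is quenched by Bu3SnH. This gives the exocyclic vinylstannane F1. Protodestannylation on silica gel in CH2Cl2 should then give 24, where the fallback rejoins the route.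

Step 12. The copper alkenyl may add sluggishly to the hindered tetrasubstituted alkene, substitute at C6 without allylic shift, or attack the wrong face of C10. The fallback sets out from ketone 8 and alkyne 16 and builds the quaternary centre by enolate coupling. Hydrozirconation of 16 with Cp2Zr(H)Cl followed by iodine should give (E)-3-(3-iodoprop-2-en-1-yl)furan F2. Palladium-catalysed α-alkenylation of the enolate of 8 (Pd2(dba)3, P(t-Bu)3, NaOt-Bu, toluene, 60 °C) is possible only at C10 and is expected anti to the axial C19 methyl, giving the α-alkenyl ketone F3. CeCl3-promoted addition of Me3SiCH2Li should give the β-hydroxysilane F4, and KH in THF should complete the Peterson olefination to 18, where the route resumes. Steps 6 to 9 are then not needed.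

Step 14. The hindered primary triflate may undergo E2 elimination back to the exocyclic alkene, or ionise with help from the neighbouring acetal oxygen, faster than it is substituted. The fallback sets out from 20 and makes the C6–C7 bond by carbonyl addition. Oxidation with DMP and NaHCO3 in CH2Cl2 should give the aldehyde F5. Barbier propargylation with 3-bromo-1-(trimethylsilyl)prop-1-yne and Zn in THF should give the homopropargylic alcohol F6. NaH, CS2 and MeI should give the xanthate F7, and Barton–McCombie deoxygenation (Bu3SnH, AIBN, toluene, 80 °C) the C-silylated enyne F8. K2CO3 in MeOH should then give 23, where the fallback rejoins the route.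

Further compounds
F1 | step 15 | 17-(tributylstannyl) derivative of 24 (exocyclic vinylstannane, E/Z) | CCCC[Sn](CCCC)(CCCC)C=C1CC[C@H]2[C@@](C)(CC[C@H]3OC(C)(C)OC[C@]23C)[C@@H]1CCc1ccoc1
F2 | step 12 | (E)-3-(3-iodoprop-2-en-1-yl)furan | I/C=C/Cc1ccoc1
F3 | step 12 | (4aS,6S,8aR)-6-[(1E)-3-(furan-3-yl)prop-1-en-1-yl]-2,2,4a,6-tetramethylhexahydro-4H-1,3-benzodioxin-5-one | O=C1[C@@](C)(CC[C@H]2OC(C)(C)OC[C@]12C)/C=C/Cc1ccoc1
F4 | step 12 | 5-[(trimethylsilyl)methyl] tertiary alcohol from F3 (C5 epimers) | C[Si](C)(C)CC1(O)[C@@](C)(CC[C@H]2OC(C)(C)OC[C@]12C)/C=C/Cc1ccoc1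
F5 | step 14 | (4aS,5S,6S,8aR)-6-[(1E)-3-(furan-3-yl)prop-1-en-1-yl]-2,2,4a,6-tetramethylhexahydro-4H-1,3-benzodioxine-5-carbaldehyde | O=C[C@H]1[C@@](C)(CC[C@H]2OC(C)(C)OC[C@]12C)/C=C/Cc1ccoc1
F6 | step 14 | 4-(trimethylsilyl)but-3-yn-1-ol carrying the ring A unit of F5 at C1 (carbinol epimers) | C[Si](C)(C)C#CCC(O)[C@H]1[C@@](C)(CC[C@H]2OC(C)(C)OC[C@]12C)/C=C/Cc1ccoc1
F7 | step 14 | S-methyl xanthate of F6 | CSC(=S)OC(CC#C[Si](C)(C)C)[C@H]1[C@@](C)(CC[C@H]2OC(C)(C)OC[C@]12C)/C=C/Cc1ccoc1
F8 | step 14 | C-trimethylsilyl derivative of 23 | C[Si](C)(C)C#CCC[C@H]1[C@@](C)(CC[C@H]2OC(C)(C)OC[C@]12C)/C=C/Cc1ccoc1
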